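All runs were generated by integration with constants of no real substance, and the scatter is random.

No flask can hold more product than it received coupling partner, and here partner and substrate are charged 1.00 equiv to one, so I write the balance of the partner, the limiting reagent.

| flask | substrate | coupling partner | initiator | remark | time |
|---|---|---|---|---|---|
| oak | 0.14 M | 1 equiv | 22 mol% | run made earlier |  |
| flask | 0.14 M | 1.00 equiv | 11 mol% |  | 2.0 h |
oak run (percent of the substrate charged)

| time / min | product / % | substrate / % |
|---|---|---|
| 2.00 | 4.1 | 96.2 |
| 4.00 | 9.0 | 92.1 |
| 10.0 | 18.7 | 81.1 |
| 25.0 | 34.9 | 64.5 |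

(scatter of a reading: 0.5 percentage points)
- percentages count the substrate that a species holds: one ended chains B counts as two
- product is meant together with its crystals
- solid, in amounts per volume of the solution: crystals
- steps thought possible: coupling partner <-> dormant form; coupling partner + chain carrier -> product + initiating radical; 2 chain carrier -> ended chains B; crystals <-> product; substrate + initiating radical -> chain carrier; 2 coupling partner -> homo dimer; initiator -> 2 initiating radical; 2 initiating radical -> ended chains A
- the concentration of product that is asked is that of its free form alone
- no earlier run changes the charge of initiator; that part of a forecast is a guess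
1. concentration of product (only what is free in solution) at 2.0 h, in M
2. concentration of substrate at 2.0 h, in M

I assume partner leaves by coupling, pseudo-first-order with rate constant κ, and by side paths that go with its concentration squared. As fractions of the charge, with b the partner left and p the product, that gives:

dp/dt = κb
db/dt = −κb(1 + ρb)
p = ln(1 + ρ(1 − exp(−κt)))/ρ

In the oak run the product slope is 0.0187 min⁻¹ up to 10.0 min, then 0.0108 min⁻¹. Extrapolating back to the start gives κ = 0.0229 min⁻¹. The fall of ln(slope) per product made equals ρ + 1/b, which gives ρ = 1.53. This ρ, the side-to-coupling ratio, is partner lost aside per partner coupled at the start.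

The flask has half the initiator, and I guess that κ follows its square root:

κ = 0.0162 min⁻¹
ρ = 2.17
p = 48.5%

That root is the weak link: a linear law would give 38.9%. But both chain-ending steps on the list are pairwise, so I keep the root, as a guess. I commit to 0.0678 M product and, since the oak run's last readings sum to 99.4%, 0.0722 M substrate.

The forecast says 0.064 M and 0.07 M, lower on product than mine, and for substrate it reasons: “I take about 50%, so 0.07 M”.

The flask gives 0.0715 M product and 0.0670 M substrate, and both values of the forecast stand within the margin.

    coupling partner ⇌ dormant form (K = 4.20, k = 0.00240 min⁻¹)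
    coupling partner + chain carrier → product + initiating radical (k = 27000 M⁻¹ s⁻¹)
    2 chain carrier → ended chains B (k = 1.00 × 10⁹ M⁻¹ s⁻¹)
    crystals ⇌ product, rate k4*(cs4 - [product]) while solid is left; crystals form when [product] > cs4 (solubility = 0.0750 M, k = 0.160 min⁻¹)
    substrate + initiating radical → chain carrier (k = 27000 M⁻¹ s⁻¹)
    2 coupling partner → homo dimer (k = 0.0930 M⁻¹ min⁻¹)
    initiator → 2 initiating radical (k = 4.10 × 10⁻⁴ min⁻¹)
    2 initiating radical → ended chains A (k = 1.50 × 10⁶ M⁻¹ s⁻¹)

At 2.00 h the flask holds 4.8% of its partner, less than the 48% of its substrate, beside 0.0259 M homo dimer. My ρ gives the partner left as exp(−κt)/(1 + ρ(1 − exp(−κt))) = 5.00%.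

In a neighbour flask charged with 0.035 M substrate, equivalents, loading and time held, my κ and ρ both halve, to 0.00811 min⁻¹ and 1.08, so p = 47.6%. The computed flask gives 46.3%.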